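**Retrosynthetic overview**
- The 3,4-dihydroxybenzoyl group at C3, the C10 side chain at the C1 bridgehead and the two terminal isopropylidene groups are added last (C3 acylation, bridgehead alkylation, double cross-metathesis) to a chiral bicyclo[3.3.1]nonane-2,4,9-trione.
- Key disconnection: the C1–C8 ring bond and the C7–allyl bond are formed in one enantioselective, desymmetrizing radical cyclization/allyl-transfer cascade on an achiral 2,2-disubstituted cyclohexane-1,3,5-trione; this sets C1, C5 and C7 together.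
- That trione comes from acetylacetone: C-prenylation, O-prenylation/Claisen rearrangement (C5–C6 bond between two quaternary carbons), then double Claisen condensation with dimethyl carbonate.
- Ring order: ring B (the C1–C5/C9 trione ring) first, ring A (the C1/C5–C9 cyclohexanone) second, by the radical step.
- Side pieces: the chain bromide from isoprene monoxide (carbinol by catalytic asymmetric allylation) and the aroyl chloride from catechol and CO2.

Assumption: bicyclo[3.3.1]nonane locants are C1 = chain-bearing bridgehead, C5 = prenyl-bearing bridgehead, C6 = CMe2, C7 = CH(prenyl); in step 4 whichever ligand enantiomer delivers the drawn product is used.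

**Step 1**
Reactants: 1 acetylacetone (pentane-2,4-dione); 2 prenyl bromide (1-bromo-3-methylbut-2-ene)
Product: 3 3-(3-methylbut-2-en-1-yl)pentane-2,4-dione
Conditions: K2CO3, acetone, reflux
Reagents that add atoms: none
Why: SN2 C-alkylation of the acetylacetone enolate by the soft allylic bromide gives the mono-C-prenyl diketone; no stereocentre is formed.

**Step 2**
Reactants: 3 3-(3-methylbut-2-en-1-yl)pentane-2,4-dione; 4 prenol (3-methylbut-2-en-1-ol)
Product: 6 3-(2-methylbut-3-en-2-yl)-3-(3-methylbut-2-en-1-yl)pentane-2,4-dione, via enol ether 5 (not isolated)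
Conditions: PPh3, DIAD, THF, 0 °C to rt; then PhMe, 120 °C (sealed tube)
Reagents that add atoms: none
Why: Mitsunobu O-alkylation of the acidic 2-substituted 1,3-diketone gives the allyl vinyl ether, and its Claisen rearrangement forms the C5–C6 bond between two quaternary carbons while turning the O-prenyl group into the 1,1-dimethylallyl group; the product is achiral.

**Step 3**
Reactants: 6 3-(2-methylbut-3-en-2-yl)-3-(3-methylbut-2-en-1-yl)pentane-2,4-dione; 7 dimethyl carbonate
Product: 9 2-(2-methylbut-3-en-2-yl)-2-(3-methylbut-2-en-1-yl)cyclohexane-1,3,5-trione, via keto ester 8 (not isolated)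
Conditions: LiN(SiMe3)2 (3.3 equiv), THF, −78 °C; (MeO)2CO (1.05 equiv), −78 to 50 °C; aq. HCl
Reagents that add atoms: none
Why: Claisen condensation of one methyl ketone enolate with the carbonate, then Dieckmann ring closure by the second enolate, is driven by the stabilised trione enolate and gives ring B; the trione has a mirror plane, so no stereocentre exists yet.

**Step 4**
Reactants: 9 2-(2-methylbut-3-en-2-yl)-2-(3-methylbut-2-en-1-yl)cyclohexane-1,3,5-trione; 10 allyl methyl sulfone (3-(methanesulfonyl)prop-1-ene)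
Product: 11 (1S,5R,7R)-6,6-dimethyl-5-(3-methylbut-2-en-1-yl)-7-(prop-2-en-1-yl)bicyclo[3.3.1]nonane-2,4,9-trione
Conditions: 4CzIPN [2,4,5,6-tetrakis(carbazol-9-yl)isophthalonitrile] (2 mol %), Mg(ClO4)2 (20 mol %), t-Bu-box [2,2'-isopropylidenebis(4-tert-butyl-2-oxazoline)] (22 mol %, whichever enantiomer leads to 11), 2,6-lutidine (1.1 equiv), 10 (4 equiv), CH2Cl2, 450 nm LED, −20 °C
Reagents that add atoms: none
Why: Proposed new method: the excited photocatalyst oxidises the magnesium–bis(oxazoline)-bound enolate of 9 to the 1,3-dicarbonyl radical, which closes 6-endo onto the terminal vinyl carbon of the axially held 1,1-dimethylallyl arm (the usual mode of 2-oxo-5-hexenyl radicals); the C7 radical then adds to 10 from the open exo face and expels the methylsulfonyl radical (SH2' allyl transfer, giving the equatorial 7-allyl group), and the reduced photocatalyst converts that radical to sulfinate; because the two enolisable CH2 positions of 9 are enantiotopic, the chiral Lewis acid decides which one cyclises and so sets C1, C5 and C7 in one step; the closest known reaction types are Mn(OAc)3-mediated 6-endo oxidative cyclisations of unsaturated 1,3-dicarbonyls to bicyclo[3.3.1]nonanes, Mg(ClO4)2/bis(oxazoline)-controlled enantioselective radical cyclisations of unsaturated β-keto esters, and photoredox allylations with allyl sulfones.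

**Step 5**
Reactants: 12 isoprene monoxide (2-methyl-2-vinyloxirane)
Product: 13 (2E)-4-bromo-2-methylbut-2-en-1-ol
Conditions: 48% aq. HBr, CuBr (5 mol %), Et2O, −20 to 0 °C
Reagents that add atoms: hydrogen bromide, Br
Why: Conjugate (SN2') opening of the vinyl epoxide by bromide, with the allylic bromide settling as the more stable primary, trisubstituted (E)-alkene in which the two CH2X groups are trans.

**Step 6**
Reactants: 13 (2E)-4-bromo-2-methylbut-2-en-1-ol
Product: 14 (2E)-4-bromo-2-methylbut-2-enal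
Conditions: activated MnO2, CH2Cl2, rt
Reagents that add atoms: none
Why: Chemoselective allylic alcohol oxidation with MnO2 leaves the allylic bromide and the (E)-alkene untouched.

**Step 7**
Reactants: 14 (2E)-4-bromo-2-methylbut-2-enal
Product: 15 (2E,4S)-1-bromo-3-methylhepta-2,6-dien-4-ol
Conditions: Bu3SnCH2CH=CH2, (S)-BINOL (10 mol %), Ti(Oi-Pr)4 (10 mol %), 4 Å sieves, CH2Cl2, −20 °C
Reagents that add atoms: allyltributylstannane, C=CC[Sn](CCCC)(CCCC)CCCC
Why: Keck asymmetric allylation, in which the (S)-BINOL–titanium Lewis acid delivers the allyl group to the same aldehyde face that gives the (S)-alcohol from benzaldehyde, sets the (S)-carbinol under neutral conditions that spare the allylic bromide.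

**Step 8**
Reactants: 15 (2E,4S)-1-bromo-3-methylhepta-2,6-dien-4-ol
Product: 16 tert-butyl{[(2E,4S)-1-bromo-3-methylhepta-2,6-dien-4-yl]oxy}dimethylsilane
Conditions: TBSOTf, 2,6-lutidine, CH2Cl2, −78 °C
Reagents that add atoms: tert-butyldimethylsilyl triflate, CC(C)(C)[Si](C)(C)OS(=O)(=O)C(F)(F)F
Why: Silyl ether formation with a silyl triflate and a non-nucleophilic base protects the alcohol without displacing the allylic bromide; the stereocentre is untouched.

**Step 9**
Reactants: 17 catechol (benzene-1,2-diol)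
Product: 18 4-bromobenzene-1,2-diol
Conditions: NBS, MeCN, −20 °C to rt
Reagents that add atoms: N-bromosuccinimide, O=C1CCC(=O)N1Br
Why: Electrophilic aromatic bromination occurs para to a hydroxyl group of the electron-rich ring.

**Step 10**
Reactants: 18 4-bromobenzene-1,2-diol
Product: 19 4-bromo-1,2-bis[(tert-butyldimethylsilyl)oxy]benzene
Conditions: TBSCl, imidazole, DMF, rt
Reagents that add atoms: tert-butyldimethylsilyl chloride, CC(C)(C)[Si](C)(C)Cl
Why: Standard silylation of both phenols gives ethers that survive organolithium chemistry and fall off with fluoride at the end.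

**Step 11**
Reactants: 19 4-bromo-1,2-bis[(tert-butyldimethylsilyl)oxy]benzene; 20 carbon dioxide
Product: 23 3,4-bis[(tert-butyldimethylsilyl)oxy]benzoyl chloride, via aryllithium 21 (not isolated), via lithium carboxylate 22 (not isolated)
Conditions: n-BuLi, THF, −78 °C; CO2; concentrate; (COCl)2, cat. DMF, CH2Cl2, 0 °C; used crude
Reagents that add atoms: oxalyl chloride, ClC(=O)C(=O)Cl
Why: Bromine–lithium exchange, carboxylation, and conversion of the lithium carboxylate to the acid chloride with oxalyl chloride proceed without free acid, so the aryl silyl ethers stay on.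

**Step 12**
Reactants: 11 (1S,5R,7R)-6,6-dimethyl-5-(3-methylbut-2-en-1-yl)-7-(prop-2-en-1-yl)bicyclo[3.3.1]nonane-2,4,9-trione
Product: 24 (1S,5R,7R)-6,6-dimethyl-5-(3-methylbut-2-en-1-yl)-7-(prop-2-en-1-yl)-2-{[2-(trimethylsilyl)ethoxy]methoxy}bicyclo[3.3.1]non-2-ene-4,9-dione
Conditions: SEMCl, i-Pr2NEt, CH2Cl2, 0 °C
Reagents that add atoms: 2-(trimethylsilyl)ethoxymethyl chloride, C[Si](C)(C)CCOCCl
Why: O-alkylation of the vinylogous acid at the less hindered oxygen (O2, next to the bridgehead C–H and away from the C5/C6 quaternary pair) gives the vinylogous ester needed for bridgehead metalation; no stereocentre is touched.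

**Step 13**
Reactants: 24 (1S,5R,7R)-6,6-dimethyl-5-(3-methylbut-2-en-1-yl)-7-(prop-2-en-1-yl)-2-{[2-(trimethylsilyl)ethoxy]methoxy}bicyclo[3.3.1]non-2-ene-4,9-dione; 16 tert-butyl{[(2E,4S)-1-bromo-3-methylhepta-2,6-dien-4-yl]oxy}dimethylsilane
Product: 26 (1S,5R,7R)-1-[(2E,4S)-4-{[tert-butyl(dimethyl)silyl]oxy}-3-methylhepta-2,6-dien-1-yl]-6,6-dimethyl-5-(3-methylbut-2-en-1-yl)-7-(prop-2-en-1-yl)-2-{[2-(trimethylsilyl)ethoxy]methoxy}bicyclo[3.3.1]non-2-ene-4,9-dione, via bridgehead organolithium 25 (not isolated)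
Conditions: LiN(i-Pr)2 (1.3 equiv), THF, −78 °C; then 16 (1.5 equiv), −78 to 0 °C
Reagents that add atoms: none
Why: Bridgehead lithiation of the bicyclic vinylogous ester (known from earlier bicyclic acylphloroglucinol syntheses) followed by SN2 alkylation with the primary allylic bromide installs the chain with retention at C1, which the bicycle enforces, and carries the (E)-alkene and (S)-carbinol in unchanged.

**Step 14**
Reactants: 26 (1S,5R,7R)-1-[(2E,4S)-4-{[tert-butyl(dimethyl)silyl]oxy}-3-methylhepta-2,6-dien-1-yl]-6,6-dimethyl-5-(3-methylbut-2-en-1-yl)-7-(prop-2-en-1-yl)-2-{[2-(trimethylsilyl)ethoxy]methoxy}bicyclo[3.3.1]non-2-ene-4,9-dione; 23 3,4-bis[(tert-butyldimethylsilyl)oxy]benzoyl chloride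
Product: 28 (1S,5S,7R)-3-{3,4-bis[(tert-butyldimethylsilyl)oxy]benzoyl}-1-[(2E,4S)-4-{[tert-butyl(dimethyl)silyl]oxy}-3-methylhepta-2,6-dien-1-yl]-6,6-dimethyl-5-(3-methylbut-2-en-1-yl)-7-(prop-2-en-1-yl)-2-{[2-(trimethylsilyl)ethoxy]methoxy}bicyclo[3.3.1]non-2-ene-4,9-dione, via vinyllithium 27 (not isolated)
Conditions: lithium 2,2,6,6-tetramethylpiperidide (1.5 equiv), THF, −78 °C; then 23, −78 °C
Reagents that add atoms: none
Why: Alkoxy-directed C3 lithiation of the vinylogous ester (no bridgehead hydrogen remains) and C-acylation with the aroyl chloride install the aryl ketone; the C5 descriptor changes from R to S only because the CIP priorities change.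

**Step 15**
Reactants: 28 (1S,5S,7R)-3-{3,4-bis[(tert-butyldimethylsilyl)oxy]benzoyl}-1-[(2E,4S)-4-{[tert-butyl(dimethyl)silyl]oxy}-3-methylhepta-2,6-dien-1-yl]-6,6-dimethyl-5-(3-methylbut-2-en-1-yl)-7-(prop-2-en-1-yl)-2-{[2-(trimethylsilyl)ethoxy]methoxy}bicyclo[3.3.1]non-2-ene-4,9-dione; 29 2-methylbut-2-ene
Product: 30 (1S,5S,7R)-3-{3,4-bis[(tert-butyldimethylsilyl)oxy]benzoyl}-1-[(2E,4S)-4-{[tert-butyl(dimethyl)silyl]oxy}-3,7-dimethylocta-2,6-dien-1-yl]-6,6-dimethyl-5,7-bis(3-methylbut-2-en-1-yl)-2-{[2-(trimethylsilyl)ethoxy]methoxy}bicyclo[3.3.1]non-2-ene-4,9-dione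
Conditions: second-generation Grubbs catalyst [RuCl2(H2IMes)(PCy3)(=CHPh)] (10 mol %), 29 (large excess), CH2Cl2, 40 °C
Reagents that add atoms: none
Why: Olefin cross-metathesis converts both terminal allyl groups (at C7 and at the chain end) into trisubstituted prenyl-type alkenes, while the existing trisubstituted alkenes do not react productively.

**Step 16**
Reactants: 30 (1S,5S,7R)-3-{3,4-bis[(tert-butyldimethylsilyl)oxy]benzoyl}-1-[(2E,4S)-4-{[tert-butyl(dimethyl)silyl]oxy}-3,7-dimethylocta-2,6-dien-1-yl]-6,6-dimethyl-5,7-bis(3-methylbut-2-en-1-yl)-2-{[2-(trimethylsilyl)ethoxy]methoxy}bicyclo[3.3.1]non-2-ene-4,9-dione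
Product: 31 (1S,5S,7R)-3-(3,4-dihydroxybenzoyl)-2-hydroxy-1-[(2E,4S)-4-hydroxy-3,7-dimethylocta-2,6-dien-1-yl]-6,6-dimethyl-5,7-bis(3-methylbut-2-en-1-yl)bicyclo[3.3.1]non-2-ene-4,9-dione (CNP0142498.1)
Conditions: tetrabutylammonium fluoride (6 equiv), THF, 0 °C to rt, degassed; aqueous work-up
Reagents that add atoms: none
Why: Fluoride-mediated desilylation removes the three silyl ethers and, by β-elimination, the SEM enol ether (good enolate leaving group) in one operation under non-acidic conditions that leave the prenyl groups, the allylic alcohol and all stereocentres alone.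

**Compound list**
1 | acetylacetone (pentane-2,4-dione) | CC(=O)CC(C)=O | starting material
2 | prenyl bromide (1-bromo-3-methylbut-2-ene) | CC(C)=CCBr | starting material
3 | 3-(3-methylbut-2-en-1-yl)pentane-2,4-dione | CC(=O)C(CC=C(C)C)C(C)=O | intermediate
4 | prenol (3-methylbut-2-en-1-ol) | CC(C)=CCO | starting material
5 | 3-(3-methylbut-2-en-1-yl)-4-[(3-methylbut-2-en-1-yl)oxy]pent-3-en-2-one (E/Z mixture) | CC(=O)C(CC=C(C)C)=C(C)OCC=C(C)C | intermediate
6 | 3-(2-methylbut-3-en-2-yl)-3-(3-methylbut-2-en-1-yl)pentane-2,4-dione | CC(=O)C(CC=C(C)C)(C(C)=O)C(C)(C)C=C | intermediate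
7 | dimethyl carbonate | COC(=O)OC | starting material
8 | methyl 4-acetyl-5,5-dimethyl-4-(3-methylbut-2-en-1-yl)-3-oxohept-6-enoate (racemic) | COC(=O)CC(=O)C(CC=C(C)C)(C(C)=O)C(C)(C)C=C | intermediate
9 | 2-(2-methylbut-3-en-2-yl)-2-(3-methylbut-2-en-1-yl)cyclohexane-1,3,5-trione (achiral; enolised in solution) | O=C1CC(=O)CC(=O)C1(CC=C(C)C)C(C)(C)C=C | intermediate
10 | allyl methyl sulfone (3-(methanesulfonyl)prop-1-ene) | C=CCS(C)(=O)=O | starting material
11 | (1S,5R,7R)-6,6-dimethyl-5-(3-methylbut-2-en-1-yl)-7-(prop-2-en-1-yl)bicyclo[3.3.1]nonane-2,4,9-trione (7-allyl exo) | C=CC[C@@H]1C[C@@H]2C(=O)[C@@](CC=C(C)C)(C(=O)CC2=O)C1(C)C | intermediate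
12 | isoprene monoxide (2-methyl-2-vinyloxirane, racemic) | CC1(C=C)CO1 | starting material
13 | (2E)-4-bromo-2-methylbut-2-en-1-ol | BrC/C=C(\C)CO | intermediate
14 | (2E)-4-bromo-2-methylbut-2-enal | BrC/C=C(\C)C=O | intermediate
15 | (2E,4S)-1-bromo-3-methylhepta-2,6-dien-4-ol | BrC/C=C(\C)[C@@H](O)CC=C | intermediate
16 | tert-butyl{[(2E,4S)-1-bromo-3-methylhepta-2,6-dien-4-yl]oxy}dimethylsilane | BrC/C=C(\C)[C@@H](O[Si](C)(C)C(C)(C)C)CC=C | intermediate
17 | catechol (benzene-1,2-diol) | Oc1ccccc1O | starting material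
18 | 4-bromobenzene-1,2-diol | Oc1ccc(Br)cc1O | intermediate
19 | 4-bromo-1,2-bis[(tert-butyldimethylsilyl)oxy]benzene | CC(C)(C)[Si](C)(C)Oc1ccc(Br)cc1O[Si](C)(C)C(C)(C)C | intermediate
20 | carbon dioxide | O=C=O | starting material
21 | {3,4-bis[(tert-butyldimethylsilyl)oxy]phenyl}lithium | [Li]c1ccc(O[Si](C)(C)C(C)(C)C)c(O[Si](C)(C)C(C)(C)C)c1 | intermediate
22 | lithium 3,4-bis[(tert-butyldimethylsilyl)oxy]benzoate | [Li+].[O-]C(=O)c1ccc(O[Si](C)(C)C(C)(C)C)c(O[Si](C)(C)C(C)(C)C)c1 | intermediate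
23 | 3,4-bis[(tert-butyldimethylsilyl)oxy]benzoyl chloride | O=C(Cl)c1ccc(O[Si](C)(C)C(C)(C)C)c(O[Si](C)(C)C(C)(C)C)c1 | intermediate
24 | (1S,5R,7R)-6,6-dimethyl-5-(3-methylbut-2-en-1-yl)-7-(prop-2-en-1-yl)-2-{[2-(trimethylsilyl)ethoxy]methoxy}bicyclo[3.3.1]non-2-ene-4,9-dione | C=CC[C@@H]1C[C@@H]2C(=O)[C@@](CC=C(C)C)(C(=O)C=C2OCOCC[Si](C)(C)C)C1(C)C | intermediate
25 | C1-lithio derivative of 24 (bridgehead organolithium) | C=CC[C@@H]1C[C@]2([Li])C(=O)[C@@](CC=C(C)C)(C(=O)C=C2OCOCC[Si](C)(C)C)C1(C)C | intermediate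
26 | (1S,5R,7R)-1-[(2E,4S)-4-{[tert-butyl(dimethyl)silyl]oxy}-3-methylhepta-2,6-dien-1-yl]-6,6-dimethyl-5-(3-methylbut-2-en-1-yl)-7-(prop-2-en-1-yl)-2-{[2-(trimethylsilyl)ethoxy]methoxy}bicyclo[3.3.1]non-2-ene-4,9-dione | C=CC[C@@H]1C[C@]2(C/C=C(\C)[C@@H](O[Si](C)(C)C(C)(C)C)CC=C)C(=O)[C@@](CC=C(C)C)(C(=O)C=C2OCOCC[Si](C)(C)C)C1(C)C | intermediate
27 | C3-lithio derivative of 26 (vinyllithium) | C=CC[C@@H]1C[C@]2(C/C=C(\C)[C@@H](O[Si](C)(C)C(C)(C)C)CC=C)C(=O)[C@@](CC=C(C)C)(C(=O)C([Li])=C2OCOCC[Si](C)(C)C)C1(C)C | intermediate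
28 | (1S,5S,7R)-3-{3,4-bis[(tert-butyldimethylsilyl)oxy]benzoyl}-1-[(2E,4S)-4-{[tert-butyl(dimethyl)silyl]oxy}-3-methylhepta-2,6-dien-1-yl]-6,6-dimethyl-5-(3-methylbut-2-en-1-yl)-7-(prop-2-en-1-yl)-2-{[2-(trimethylsilyl)ethoxy]methoxy}bicyclo[3.3.1]non-2-ene-4,9-dione | C=CC[C@@H]1C[C@]2(C/C=C(\C)[C@@H](O[Si](C)(C)C(C)(C)C)CC=C)C(=O)[C@@](CC=C(C)C)(C(=O)C(C(=O)c3ccc(O[Si](C)(C)C(C)(C)C)c(O[Si](C)(C)C(C)(C)C)c3)=C2OCOCC[Si](C)(C)C)C1(C)C | intermediate
29 | 2-methylbut-2-ene | CC=C(C)C | starting material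
30 | (1S,5S,7R)-3-{3,4-bis[(tert-butyldimethylsilyl)oxy]benzoyl}-1-[(2E,4S)-4-{[tert-butyl(dimethyl)silyl]oxy}-3,7-dimethylocta-2,6-dien-1-yl]-6,6-dimethyl-5,7-bis(3-methylbut-2-en-1-yl)-2-{[2-(trimethylsilyl)ethoxy]methoxy}bicyclo[3.3.1]non-2-ene-4,9-dione | CC(C)=CC[C@@H]1C[C@]2(C/C=C(\C)[C@@H](O[Si](C)(C)C(C)(C)C)CC=C(C)C)C(=O)[C@@](CC=C(C)C)(C(=O)C(C(=O)c3ccc(O[Si](C)(C)C(C)(C)C)c(O[Si](C)(C)C(C)(C)C)c3)=C2OCOCC[Si](C)(C)C)C1(C)C | intermediate
31 | (1S,5S,7R)-3-(3,4-dihydroxybenzoyl)-2-hydroxy-1-[(2E,4S)-4-hydroxy-3,7-dimethylocta-2,6-dien-1-yl]-6,6-dimethyl-5,7-bis(3-methylbut-2-en-1-yl)bicyclo[3.3.1]non-2-ene-4,9-dione | CC(C)=CC[C@@H]1C[C@]2(C/C=C(\C)[C@@H](O)CC=C(C)C)C(=O)[C@@](CC=C(C)C)(C(=O)C(C(=O)c3ccc(O)c(O)c3)=C2O)C1(C)C | target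

**Step count**
Total: 16 steps (9 on the main line, 4 for the chain bromide, 3 for the aroyl chloride).
Longest linear sequence: 9 steps (1, 2, 3, 4, 12, 13, 14, 15, 16).

**Three steps most likely to fail, with fallbacks**

Step 4 is the riskiest. Two things can go wrong: the chiral magnesium complex may not distinguish the two enantiotopic enol positions well, and the radical may close 5-exo onto the C5 prenyl group to give a bicyclo[3.2.1]octane. The second worry is eased by conformation: the tert-alkyl arm should sit pseudo-axial on the flat trione, because an equatorial 1,1-dimethylallyl group would eclipse both flanking carbonyls. That puts its vinyl group over C1/C3 and leaves the prenyl group in the ring plane, out of reach. If enantiocontrol fails, the fallback sets out from 9. The same cascade is run with Mg(ClO4)2 and no chiral ligand to give the racemic bicyclic trione F1. Treatment with SEMCl and i-Pr2NEt gives the racemic enol ether F2. In the bridgehead alkylation, LiN(i-Pr)2 is replaced by 0.55 equiv of C2-symmetric lithium bis(1-phenylethyl)amide with LiCl (whichever amide enantiomer metalates the (1S) series faster). Only the wanted enantiomer is then lithiated and alkylated by 16 (kinetic resolution by a chiral lithium amide). The unreacted enantiomer is separated, and the route is rejoined at 26.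

Step 3 may suffer from retro-Claisen cleavage of the non-enolisable 1,3-diketone by methoxide, or from a slow second condensation. The fallback sets out from 6. The mono-lithium enolate (LiN(SiMe3)2, −78 °C) is acylated with 1,1'-carbonyldiimidazole to give the keto acyl imidazolide F3. The ring is then closed by soft enolisation (MgBr2·OEt2, i-Pr2NEt, CH2Cl2) as an intramolecular C-acylation with no alkoxide present. The route is rejoined at 9.

Step 13 may give competing C3 metalation or a slow SN2 reaction with the hindered, oxygenated bromide 16. The fallback sets out from 24 and builds the chain on the core instead. Aldehyde 14 is converted with HC(OMe)3 and catalytic pyridinium p-toluenesulfonate into the small dimethyl acetal F4. Lithiated 24 is alkylated with it to give the bridgehead-alkylated acetal F5. Oxalic acid on wet silica gel unmasks the enal F6. Keck allylation under the conditions of step 7 (reagent control) gives the homoallylic alcohol F7. Silylation with TBSOTf and 2,6-lutidine rejoins the route at 26.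

**Further compounds**
F1 | step 4 | rac-(1S*,5R*,7R*)-6,6-dimethyl-5-(3-methylbut-2-en-1-yl)-7-(prop-2-en-1-yl)bicyclo[3.3.1]nonane-2,4,9-trione (racemate; one enantiomer drawn) | C=CC[C@@H]1C[C@@H]2C(=O)[C@@](CC=C(C)C)(C(=O)CC2=O)C1(C)C
F2 | step 4 | rac-(1S*,5R*,7R*)-6,6-dimethyl-5-(3-methylbut-2-en-1-yl)-7-(prop-2-en-1-yl)-2-{[2-(trimethylsilyl)ethoxy]methoxy}bicyclo[3.3.1]non-2-ene-4,9-dione (racemate; one enantiomer drawn) | C=CC[C@@H]1C[C@@H]2C(=O)[C@@](CC=C(C)C)(C(=O)C=C2OCOCC[Si](C)(C)C)C1(C)C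
F3 | step 3 | 4-acetyl-1-(1H-imidazol-1-yl)-5,5-dimethyl-4-(3-methylbut-2-en-1-yl)hept-6-ene-1,3-dione (racemic) | O=C(CC(=O)C(CC=C(C)C)(C(C)=O)C(C)(C)C=C)n1ccnc1
F4 | step 13 | (2E)-4-bromo-1,1-dimethoxy-2-methylbut-2-ene | BrC/C=C(\C)C(OC)OC
F5 | step 13 | (1S,5R,7R)-1-[(2E)-4,4-dimethoxy-3-methylbut-2-en-1-yl]-6,6-dimethyl-5-(3-methylbut-2-en-1-yl)-7-(prop-2-en-1-yl)-2-{[2-(trimethylsilyl)ethoxy]methoxy}bicyclo[3.3.1]non-2-ene-4,9-dione | C=CC[C@@H]1C[C@]2(C/C=C(\C)C(OC)OC)C(=O)[C@@](CC=C(C)C)(C(=O)C=C2OCOCC[Si](C)(C)C)C1(C)C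
F6 | step 13 | (1S,5R,7R)-6,6-dimethyl-5-(3-methylbut-2-en-1-yl)-1-[(2E)-3-methyl-4-oxobut-2-en-1-yl]-7-(prop-2-en-1-yl)-2-{[2-(trimethylsilyl)ethoxy]methoxy}bicyclo[3.3.1]non-2-ene-4,9-dione | C=CC[C@@H]1C[C@]2(C/C=C(\C)C=O)C(=O)[C@@](CC=C(C)C)(C(=O)C=C2OCOCC[Si](C)(C)C)C1(C)C
F7 | step 13 | (1S,5R,7R)-1-[(2E,4S)-4-hydroxy-3-methylhepta-2,6-dien-1-yl]-6,6-dimethyl-5-(3-methylbut-2-en-1-yl)-7-(prop-2-en-1-yl)-2-{[2-(trimethylsilyl)ethoxy]methoxy}bicyclo[3.3.1]non-2-ene-4,9-dione | C=CC[C@@H]1C[C@]2(C/C=C(\C)[C@@H](O)CC=C)C(=O)[C@@](CC=C(C)C)(C(=O)C=C2OCOCC[Si](C)(C)C)C1(C)C
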